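(Readings and results come from a simulation from invented constants, noise included.)

I decide to reckon this flask from the run with equal charges, the zero of the scale for a step in which substrate meets reagent.

| setting | maple | cedar | flask |
|---|---|---|---|
| substrate | 0.17 M | 0.17 M | 0.17 M |
| reagent | 0.17 M | 0.26 M | 0.119 M |
| remark | run made earlier | run made earlier |  |
| time |  |  | 20 h |

| run | time / h | isomer of the product / % | substrate / % | intermediate / % | target / % |
|---|---|---|---|---|---|
| maple | 2.50 | 0.5 | 96.1 | 2.8 | 0.9 |
| maple | 5.00 | 0.1 | 92.2 | 5.5 | 1.2 |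
| maple | 8.00 | 1.7 | 88.1 | 8.4 | 2.2 |
| maple | 10.0 | 2.2 | 85.5 | 9.7 | 2.7 |
| maple | 12.0 | 2.6 | 83.1 | 10.8 | 3.2 |
| maple | 15.0 | 3.5 | 79.6 | 12.6 | 4.4 |
| cedar | 1.33 | 0 | 96.3 | 2.8 | 1.2 |
| cedar | 2.00 | 0 | 95.6 | 3.7 | 0.4 |
| cedar | 4.00 | 0.3 | 90.4 | 7.2 | 2.0 |
| cedar | 6.00 | 1.3 | 86.0 | 9.7 | 3.0 |
| cedar | 10.0 | 2.3 | 78.6 | 14.3 | 4.9 |
| cedar | 15.0 | 5.2 | 70.1 | 18.5 | 6.3 |

(standard deviation of a reading: 0.3 percentage points)



- the species in which most of what was charged as substrate, at 20 h sits (isomer of the product / target / substrate / intermediate)
- the largest share itself, whichever of these holds it, in percent of the substrate charged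

In maple, c(substrate) and c(reagent) start alike, and if each substrate takes one reagent in a step of first order in each, they stay alike and the reciprocal of c(substrate) rises in a straight line with time. That rise per hour is what I carry, the equal-charge constant k, here 0.101 M⁻¹ h⁻¹, a reading from maple at 15.0 h.

But cedar has unequal charges, so there I take the logarithm of c(reagent)/c(substrate), which rises by k times the difference of the charges. At 15.0 h it reads 0.102 M⁻¹ h⁻¹, so one constant serves both runs.

In the flask the reagent is the limiting reagent, 0.119 M against 0.17 M of substrate. So by my reckoning c(substrate)/c(reagent) reaches 1.58 at 20 h, which leaves 81.5% of the substrate. That is more than the 18.5% shared by intermediate, target and isomer of the product.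

The forecast says substrate at 81.5%: “Substrate therefore clearly holds the largest share.”

The flask gives substrate at 81.5%.

    intermediate ⇌ target (K = 0.330, k = 0.680 h⁻¹)
    intermediate ⇌ isomer of the product (K = 3.00, k = 0.0350 h⁻¹)
    substrate + reagent → intermediate + released group (k = 0.100 M⁻¹ h⁻¹)

The forecast's 81.5% would stand 5 points off in a flask with reagent at 0.155 M, the time held, or with a time of 27.6 h, the amounts held. The neighbour flask has the same charges and is read at 5.0 h. There k gives a ratio of 1.47 and 94.4% of the substrate, and that flask holds 94.5%.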